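**Retrosynthetic overview**

1. Isouvarinol 24 ⇐ desilylation and BCl3 dealkylation of the protected (2S)-flavanone 22. Ring C (O1–C2 bond, C2 stereocentre) is closed last by a catalytic enantioselective oxa-Michael addition of the one free phenol of chalcone 21.
2. Chalcone 21 ⇐ cinnamoylation of phenol 17 at its one free ring carbon, C4a (bromination, then aryllithium plus cinnamic Weinreb amide).
3. The strategy rests on ring A (C4a, C5, C6, C7, C8, C8a): it is fully substituted, with oxygens at C5, C7 and C8a and two different benzyl arms at C6 and C8, so it is assembled rather than substituted. Benzannulation of cyclobutenone 6 with siloxyalkyne 13 makes C8a–C8, C7–C6 and C8a–C4a, with one arm on each partner and the three oxygens masked differently (OH, OTIPS, OEt).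
4. 6 ⇐ ethoxyacetylene + 2-(benzyloxy)benzyl bromide 2, then ketene [2+2]. 13 ⇐ arylacetate 11 (Negishi benzylation with the same bromide 2) by ynolate rearrangement and O-silylation.
5. Ring order: ring A (step 8), then ring C (step 11); ring B and the three arm rings are purchased.

Key step: step 8

Assumption: one of the two pseudo-enantiomeric bifunctional thioureas (quinidine- or quinine-derived) is taken to give the 2S flavanone in step 11; a test cyclisation settles the choice.

Abbreviations: BnO = benzyloxy; TIPS = triisopropylsilyl; "C6 arm" = 2-(benzyloxy)benzyl; "C8 arm" = 2-(benzyloxy)-5-[2-(benzyloxy)benzyl]benzyl. Flavanone numbering is used for ring A throughout.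

**Route**

Step 1
Reactants: 1 2-(benzyloxy)benzyl alcohol
Product: 2 2-(benzyloxy)benzyl bromide
Conditions: PBr3, CH2Cl2, 0 °C
Reagents that add atoms: phosphorus tribromide, BrP(Br)Br
Why: The primary benzylic alcohol is converted to the bromide by SN2 displacement of its phosphite ester, which leaves the aryl benzyl ether untouched.

Step 2
Reactants: 3 ethoxyacetylene; 2 2-(benzyloxy)benzyl bromide
Product: 5 1-(benzyloxy)-2-(3-ethoxyprop-2-yn-1-yl)benzene, via lithium ethoxyacetylide 4 (not isolated)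
Conditions: n-BuLi, THF, −78 °C; then 2, HMPA, −78 °C → rt
Reagents that add atoms: none
Why: SN2 alkylation of a lithium alkoxyacetylide by a reactive benzylic bromide in THF/HMPA should give the 1-ethoxyalkyne, the acetylide being too weak a base to isomerise the product.

Step 3
Reactants: 5 1-(benzyloxy)-2-(3-ethoxyprop-2-yn-1-yl)benzene
Product: 6 2-[2-(benzyloxy)benzyl]-3-ethoxycyclobut-2-en-1-one
Conditions: ketene (gas, from acetone pyrolysis), CH2Cl2, 0 °C → rt
Reagents that add atoms: ketene, C=C=O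
Why: Polar [2+2] cycloaddition of ketene with a 1-alkoxyalkyne, in which the nucleophilic benzyl-bearing alkyne carbon bonds to the ketene carbonyl carbon, should give the 2-substituted 3-ethoxycyclobutenone as the only regioisomer.

Step 4
Reactants: 7 methyl 2-(2-hydroxyphenyl)acetate
Product: 8 methyl 2-[2-(benzyloxy)phenyl]acetate
Conditions: BnBr, K2CO3, DMF, rt
Reagents that add atoms: benzyl bromide, BrCc1ccccc1
Why: Williamson etherification of the phenoxide, which is alkylated faster than it lactonises onto the ester.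

Step 5
Reactants: 8 methyl 2-[2-(benzyloxy)phenyl]acetate
Product: 9 methyl 2-[2-(benzyloxy)-5-bromophenyl]acetate
Conditions: NBS, MeCN, 0 °C → rt, dark
Reagents that add atoms: N-bromosuccinimide, O=C1CCC(=O)N1Br
Why: Electrophilic aromatic bromination in a polar solvent goes para to the alkoxy group of the activated ring, and the unactivated benzyl ring and the benzylic positions do not react without radical initiation.

Step 6
Reactants: 2 2-(benzyloxy)benzyl bromide; 9 methyl 2-[2-(benzyloxy)-5-bromophenyl]acetate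
Product: 11 methyl 2-{2-(benzyloxy)-5-[2-(benzyloxy)benzyl]phenyl}acetate, via [2-(benzyloxy)benzyl]zinc bromide 10 (not isolated)
Conditions: 2, Zn dust, LiCl, THF, 0 °C → rt; then 9, Pd(OAc)2 (2 mol %), SPhos (4 mol %), THF, rt → 50 °C
Reagents that add atoms: none
Why: Negishi sp3–sp2 coupling of a benzylic zinc reagent with an aryl bromide builds the diarylmethane, and the organozinc neither adds to the ester nor deprotonates it.

Step 7
Reactants: 11 methyl 2-{2-(benzyloxy)-5-[2-(benzyloxy)benzyl]phenyl}acetate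
Product: 13 triisopropyl[(3-{2-(benzyloxy)-5-[2-(benzyloxy)benzyl]phenyl}prop-1-yn-1-yl)oxy]silane, via lithium ynolate 12 (not isolated)
Conditions: CH2Br2, LiTMP, THF, −78 °C; then 11; then n-BuLi, −78 → 0 °C; then i-Pr3SiCl, −78 °C → rt
Reagents that add atoms: dibromomethane, BrCBr; triisopropylsilyl chloride, CC(C)[Si](Cl)(C(C)C)C(C)C
Why: Kowalski ynolate formation, in which dibromomethyllithium adds to the ester carbonyl at −78 °C, bromine–lithium exchange on the derived bromo enolate triggers 1,2-migration of the arylmethyl group to give ynolate 12, and the bulky silyl chloride then silylates on oxygen.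

Step 8
Reactants: 6 2-[2-(benzyloxy)benzyl]-3-ethoxycyclobut-2-en-1-one; 13 triisopropyl[(3-{2-(benzyloxy)-5-[2-(benzyloxy)benzyl]phenyl}prop-1-yn-1-yl)oxy]silane
Product: 17 2-(C8 arm)-4-(C6 arm)-5-ethoxy-3-(TIPS-oxy)phenol, via vinylketene 14 (not isolated), via vinylcyclobutenone 15 (not isolated), via dienylketene 16 (not isolated)
Conditions: degassed toluene, 80 °C then 110 °C, sealed tube, 13 in slight excess
Reagents that add atoms: none
Why: Heating opens cyclobutenone 6 by 4π-electrocyclic cleavage of its C1–C4 bond to vinylketene 14, whose ketene C=C adds to the siloxyalkyne in a polar [2+2] cycloaddition to give 4-vinylcyclobutenone 15; a second 4π opening gives dienylketene 16, and 6π-electrocyclisation followed by tautomerisation should deliver phenol 17. This is the Danheiser benzannulation of a cyclobutenone with a siloxyalkyne, the closest known use being the preparation of monosilylated resorcinols. Ring A is closed in the last pericyclic event, a thermal disrotatory 6π-electrocyclisation that joins the ketene carbon (C8a) to the terminal methylene (C4a), after the [2+2]/ring-opening sequence has made C8a–C8 and C7–C6. No stereocentre results, because the only sp3 centre created (the quaternary carbon of 15) is destroyed on ring opening. The step needs one regiochemistry in the ketene–alkyne [2+2], and the polarisation of the ynol ether secures it: the nucleophilic arm-bearing carbon bonds to the ketene carbonyl carbon, so the C8 arm ends ortho to the new phenol and the silyloxy group at C7, and each arm stays on the partner that carried it. The slight excess of alkyne limits acylation of the product phenol by the vinylketene.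

Step 9
Reactants: 17 2-(C8 arm)-4-(C6 arm)-5-ethoxy-3-(TIPS-oxy)phenol
Product: 18 2-bromo-6-(C8 arm)-4-(C6 arm)-3-ethoxy-5-(TIPS-oxy)phenol
Conditions: NBS (1.0 equiv), CH2Cl2, −78 → −20 °C
Reagents that add atoms: N-bromosuccinimide, O=C1CCC(=O)N1Br
Why: Electrophilic bromination goes to the only unsubstituted carbon of the trioxygenated ring (C4a, ortho to OH and para to OTIPS), which is far more nucleophilic than the mono-alkoxy arm rings.

Step 10
Reactants: 18 2-bromo-6-(C8 arm)-4-(C6 arm)-3-ethoxy-5-(TIPS-oxy)phenol; 19 (E)-N-methoxy-N-methylcinnamamide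
Product: 21 (E)-1-[3-(C8 arm)-5-(C6 arm)-6-ethoxy-2-hydroxy-4-(TIPS-oxy)phenyl]-3-phenylprop-2-en-1-one, via dilithiated aryl phenoxide 20 (not isolated)
Conditions: n-BuLi (2.1 equiv), THF, −78 °C; then 19, −78 → −20 °C; aq NH4Cl
Reagents that add atoms: none
Why: Deprotonation of the phenol and bromine–lithium exchange give an aryllithium at C4a that adds once to the Weinreb amide through a stable chelated tetrahedral intermediate, so the 2'-hydroxychalcone is released only on work-up and no Lewis acid touches the benzyl or silyl ethers.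

Step 11
Reactants: 21 (E)-1-[3-(C8 arm)-5-(C6 arm)-6-ethoxy-2-hydroxy-4-(TIPS-oxy)phenyl]-3-phenylprop-2-en-1-one
Product: 22 (2S)-8-(C8 arm)-6-(C6 arm)-5-ethoxy-2-phenyl-7-(TIPS-oxy)chroman-4-one
Conditions: quinidine- or quinine-derived 3,5-bis(trifluoromethyl)phenyl thiourea (10 mol %, pseudo-enantiomer as required for 2S), toluene, −20 °C
Reagents that add atoms: none
Why: Enantioselective intramolecular oxa-Michael addition of a 2'-hydroxychalcone under bifunctional cinchona-thiourea catalysis, in which the thiourea hydrogen-bonds the enone carbonyl and the quinuclidine activates the only free phenol (future O1), which closes ring C 6-endo-trig onto one face of the β-carbon under catalyst control to set C2 as S, closure through O5 being impossible because it is an ethyl ether.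

Step 12
Reactants: 22 (2S)-8-(C8 arm)-6-(C6 arm)-5-ethoxy-2-phenyl-7-(TIPS-oxy)chroman-4-one
Product: 23 (2S)-8-(C8 arm)-6-(C6 arm)-5-ethoxy-7-hydroxy-2-phenylchroman-4-one
Conditions: TBAF, AcOH, THF, 0 °C
Reagents that add atoms: none
Why: Fluoride cleaves the aryl silyl ether para to the C4 carbonyl very readily, and the acetic acid buffer keeps the medium non-basic so that retro-oxa-Michael opening cannot scramble C2.

Step 13
Reactants: 23 (2S)-8-(C8 arm)-6-(C6 arm)-5-ethoxy-7-hydroxy-2-phenylchroman-4-one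
Product: 24 isouvarinol, (2S)-5,7-dihydroxy-8-[2-hydroxy-5-(2-hydroxybenzyl)benzyl]-6-(2-hydroxybenzyl)-2-phenylchroman-4-one
Conditions: BCl3 (excess), pentamethylbenzene, CH2Cl2, −78 °C → 0 °C; MeOH quench
Reagents that add atoms: none
Why: Boron trichloride with pentamethylbenzene as cation scavenger removes the three aryl benzyl ethers at low temperature, and on warming the C5 ethyl ether is cleaved by chelation-assisted dealkylation through the boron chelate with the C4 carbonyl, all without base, so C2 should keep its configuration.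

**Compound list**

1 | 2-(benzyloxy)benzyl alcohol | OCc1ccccc1OCc1ccccc1 | starting material
2 | 2-(benzyloxy)benzyl bromide | BrCc1ccccc1OCc1ccccc1 | intermediate
3 | ethoxyacetylene | CCOC#C | starting material
4 | lithium ethoxyacetylide | CCOC#C[Li] | intermediate
5 | 1-(benzyloxy)-2-(3-ethoxyprop-2-yn-1-yl)benzene | CCOC#CCc1ccccc1OCc1ccccc1 | intermediate
6 | 2-[2-(benzyloxy)benzyl]-3-ethoxycyclobut-2-en-1-one | CCOC1=C(Cc2ccccc2OCc2ccccc2)C(=O)C1 | intermediate
7 | methyl 2-(2-hydroxyphenyl)acetate | COC(=O)Cc1ccccc1O | starting material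
8 | methyl 2-[2-(benzyloxy)phenyl]acetate | COC(=O)Cc1ccccc1OCc1ccccc1 | intermediate
9 | methyl 2-[2-(benzyloxy)-5-bromophenyl]acetate | COC(=O)Cc1cc(Br)ccc1OCc1ccccc1 | intermediate
10 | [2-(benzyloxy)benzyl]zinc bromide | Br[Zn]Cc1ccccc1OCc1ccccc1 | intermediate
11 | methyl 2-{2-(benzyloxy)-5-[2-(benzyloxy)benzyl]phenyl}acetate | COC(=O)Cc1cc(Cc2ccccc2OCc2ccccc2)ccc1OCc1ccccc1 | intermediate
12 | lithium 3-{2-(benzyloxy)-5-[2-(benzyloxy)benzyl]phenyl}prop-1-yn-1-olate | [Li]OC#CCc1cc(Cc2ccccc2OCc2ccccc2)ccc1OCc1ccccc1 | intermediate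
13 | triisopropyl[(3-{2-(benzyloxy)-5-[2-(benzyloxy)benzyl]phenyl}prop-1-yn-1-yl)oxy]silane | CC(C)[Si](OC#CCc1cc(Cc2ccccc2OCc2ccccc2)ccc1OCc1ccccc1)(C(C)C)C(C)C | intermediate
14 | 2-[2-(benzyloxy)benzyl]-3-ethoxybuta-1,3-dien-1-one (vinylketene) | CCOC(=C)C(Cc1ccccc1OCc1ccccc1)=C=O | intermediate
15 | 4-[2-(benzyloxy)benzyl]-4-(1-ethoxyvinyl)-2-(C8 arm)-3-(TIPS-oxy)cyclobut-2-en-1-one (racemic) | O=C1C(Cc2cc(Cc3ccccc3OCc3ccccc3)ccc2OCc2ccccc2)=C(O[Si](C(C)C)(C(C)C)C(C)C)C1(Cc1ccccc1OCc1ccccc1)C(OCC)=C | intermediate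
16 | 2-(C8 arm)-4-[2-(benzyloxy)benzyl]-5-ethoxy-3-(TIPS-oxy)hexa-1,3,5-trien-1-one (dienylketene) | O=C=C(Cc1cc(Cc2ccccc2OCc2ccccc2)ccc1OCc1ccccc1)C(O[Si](C(C)C)(C(C)C)C(C)C)=C(Cc1ccccc1OCc1ccccc1)C(OCC)=C | intermediate
17 | 2-{2-(benzyloxy)-5-[2-(benzyloxy)benzyl]benzyl}-4-[2-(benzyloxy)benzyl]-5-ethoxy-3-[(triisopropylsilyl)oxy]phenol | Oc1cc(OCC)c(Cc2ccccc2OCc2ccccc2)c(O[Si](C(C)C)(C(C)C)C(C)C)c1Cc1cc(Cc2ccccc2OCc2ccccc2)ccc1OCc1ccccc1 | intermediate
18 | 2-bromo-6-{2-(benzyloxy)-5-[2-(benzyloxy)benzyl]benzyl}-4-[2-(benzyloxy)benzyl]-3-ethoxy-5-[(triisopropylsilyl)oxy]phenol | Oc1c(Br)c(OCC)c(Cc2ccccc2OCc2ccccc2)c(O[Si](C(C)C)(C(C)C)C(C)C)c1Cc1cc(Cc2ccccc2OCc2ccccc2)ccc1OCc1ccccc1 | intermediate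
19 | (E)-N-methoxy-N-methylcinnamamide | CON(C)C(=O)/C=C/c1ccccc1 | starting material
20 | lithium 2-lithio-6-(C8 arm)-4-(C6 arm)-3-ethoxy-5-(TIPS-oxy)phenoxide | [Li]Oc1c([Li])c(OCC)c(Cc2ccccc2OCc2ccccc2)c(O[Si](C(C)C)(C(C)C)C(C)C)c1Cc1cc(Cc2ccccc2OCc2ccccc2)ccc1OCc1ccccc1 | intermediate
21 | (E)-1-[3-{2-(benzyloxy)-5-[2-(benzyloxy)benzyl]benzyl}-5-[2-(benzyloxy)benzyl]-6-ethoxy-2-hydroxy-4-[(triisopropylsilyl)oxy]phenyl]-3-phenylprop-2-en-1-one | O=C(/C=C/c1ccccc1)c1c(O)c(Cc2cc(Cc3ccccc3OCc3ccccc3)ccc2OCc2ccccc2)c(O[Si](C(C)C)(C(C)C)C(C)C)c(Cc2ccccc2OCc2ccccc2)c1OCC | intermediate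
22 | (2S)-8-{2-(benzyloxy)-5-[2-(benzyloxy)benzyl]benzyl}-6-[2-(benzyloxy)benzyl]-5-ethoxy-2-phenyl-7-[(triisopropylsilyl)oxy]chroman-4-one | O=C1C[C@@H](c2ccccc2)Oc2c(Cc3cc(Cc4ccccc4OCc4ccccc4)ccc3OCc3ccccc3)c(O[Si](C(C)C)(C(C)C)C(C)C)c(Cc3ccccc3OCc3ccccc3)c(OCC)c21 | intermediate
23 | (2S)-8-{2-(benzyloxy)-5-[2-(benzyloxy)benzyl]benzyl}-6-[2-(benzyloxy)benzyl]-5-ethoxy-7-hydroxy-2-phenylchroman-4-one | O=C1C[C@@H](c2ccccc2)Oc2c(Cc3cc(Cc4ccccc4OCc4ccccc4)ccc3OCc3ccccc3)c(O)c(Cc3ccccc3OCc3ccccc3)c(OCC)c21 | intermediate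
24 | isouvarinol, (2S)-5,7-dihydroxy-8-[2-hydroxy-5-(2-hydroxybenzyl)benzyl]-6-(2-hydroxybenzyl)-2-phenylchroman-4-one | O=C1C[C@@H](c2ccccc2)Oc2c(Cc3cc(Cc4ccccc4O)ccc3O)c(O)c(Cc3ccccc3O)c(O)c21 | target

**Step count and risks**

Total steps: 13. Longest linear sequence: 10 steps (7 → 8 → 9 → 11 → 13 → 17 → 18 → 21 → 22 → 23 → 24; steps 4 to 13).

Steps most likely to fail:

1. Step 8 (benzannulation). The 3-ethoxycyclobutenone is a vinylogous ester and may open to the vinylketene only slowly, so the siloxyalkyne could degrade, or the product phenol could be acylated by the vinylketene, before the cascade is complete. Fallback (sets out from bromide 2, returns at phenol 17): the same vinylketene is generated at room temperature by 1,4-dehydrochlorination instead of ring opening. Ethyl acetoacetate is C-alkylated with 2 (NaOEt, EtOH) to ethyl 2-[2-(benzyloxy)benzyl]-3-oxobutanoate F1. Triethyl orthoformate with catalytic H2SO4 in EtOH gives the enol ether ethyl 2-[2-(benzyloxy)benzyl]-3-ethoxybut-2-enoate F2. KOH in aqueous EtOH gives 2-[2-(benzyloxy)benzyl]-3-ethoxybut-2-enoic acid F3, and oxalyl chloride with catalytic DMF gives 2-[2-(benzyloxy)benzyl]-3-ethoxybut-2-enoyl chloride F4. Slow addition of Et3N to F4 and 13 in toluene at rt should form vinylketene 14 by γ-deprotonation and trap it as vinylcyclobutenone 15, which is then heated (80–110 °C) through 16 to 17.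

2. Step 7 (ynolate formation). The arylacetate is unusually acidic, so enolisation by the lithium bases may compete with carbonyl addition of dibromomethyllithium and no ynolate would form. Fallback (sets out from ester 11, returns at siloxyalkyne 13): the ynolate is made by oxidation of a lithium acetylide instead. DIBAL-H (CH2Cl2, −78 °C) reduces 11 to {2-(benzyloxy)-5-[2-(benzyloxy)benzyl]phenyl}acetaldehyde F5. Ohira–Bestmann homologation (dimethyl (1-diazo-2-oxopropyl)phosphonate, K2CO3, MeOH, 0 °C) gives 1-(benzyloxy)-4-[2-(benzyloxy)benzyl]-2-(prop-2-yn-1-yl)benzene F6. Lithiation (n-BuLi, THF, −78 °C) and oxidation with lithium tert-butyl peroxide (from t-BuOOH and LiHMDS, −78 → 0 °C) should give ynolate 12, which is silylated with i-Pr3SiOTf to 13.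

3. Step 11 (enantioselective ring closure). Uncatalysed cyclisation and reversible retro-oxa-Michael opening may erode the enantiomeric excess, and the C8 arm next to the nucleophilic phenol may weaken facial discrimination by the catalyst. Fallback (sets out from bromophenol 18, returns at flavanone 22): ring C is closed first without a stereocentre and C2 is then set by asymmetric conjugate arylation. Dianion 20, made as in step 10, is quenched with N-methoxy-N-methylacetamide to give 1-[3-(C8 arm)-5-(C6 arm)-6-ethoxy-2-hydroxy-4-(TIPS-oxy)phenyl]ethan-1-one F7. DMF dimethyl acetal (toluene, 80 °C) gives the enaminone (E)-3-(dimethylamino)-1-[3-(C8 arm)-5-(C6 arm)-6-ethoxy-2-hydroxy-4-(TIPS-oxy)phenyl]prop-2-en-1-one F8. Catalytic TsOH in CH2Cl2 closes it through the same single free phenol to 8-(C8 arm)-6-(C6 arm)-5-ethoxy-7-(TIPS-oxy)-4H-chromen-4-one F9. Pd-catalysed conjugate addition of phenylboronic acid (Pd(OCOCF3)2, t-BuPyOX, NH4PF6, H2O, ClCH2CH2Cl, 60 °C) then sets C2 under ligand control to give 22. The (R)-ligand is expected to give 2S by analogy with cyclic enones, and this would be checked on the first sample.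

**Further compounds**

F1 | step 8 | ethyl 2-[2-(benzyloxy)benzyl]-3-oxobutanoate | CCOC(=O)C(Cc1ccccc1OCc1ccccc1)C(C)=O
F2 | step 8 | ethyl 2-[2-(benzyloxy)benzyl]-3-ethoxybut-2-enoate | CCOC(=O)C(Cc1ccccc1OCc1ccccc1)=C(C)OCC
F3 | step 8 | 2-[2-(benzyloxy)benzyl]-3-ethoxybut-2-enoic acid | OC(=O)C(Cc1ccccc1OCc1ccccc1)=C(C)OCC
F4 | step 8 | 2-[2-(benzyloxy)benzyl]-3-ethoxybut-2-enoyl chloride | ClC(=O)C(Cc1ccccc1OCc1ccccc1)=C(C)OCC
F5 | step 7 | {2-(benzyloxy)-5-[2-(benzyloxy)benzyl]phenyl}acetaldehyde | O=CCc1cc(Cc2ccccc2OCc2ccccc2)ccc1OCc1ccccc1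
F6 | step 7 | 1-(benzyloxy)-4-[2-(benzyloxy)benzyl]-2-(prop-2-yn-1-yl)benzene | C#CCc1cc(Cc2ccccc2OCc2ccccc2)ccc1OCc1ccccc1
F7 | step 11 | 1-[3-{2-(benzyloxy)-5-[2-(benzyloxy)benzyl]benzyl}-5-[2-(benzyloxy)benzyl]-6-ethoxy-2-hydroxy-4-[(triisopropylsilyl)oxy]phenyl]ethan-1-one | CC(=O)c1c(O)c(Cc2cc(Cc3ccccc3OCc3ccccc3)ccc2OCc2ccccc2)c(O[Si](C(C)C)(C(C)C)C(C)C)c(Cc2ccccc2OCc2ccccc2)c1OCC
F8 | step 11 | (E)-3-(dimethylamino)-1-[3-{2-(benzyloxy)-5-[2-(benzyloxy)benzyl]benzyl}-5-[2-(benzyloxy)benzyl]-6-ethoxy-2-hydroxy-4-[(triisopropylsilyl)oxy]phenyl]prop-2-en-1-one | CN(C)/C=C/C(=O)c1c(O)c(Cc2cc(Cc3ccccc3OCc3ccccc3)ccc2OCc2ccccc2)c(O[Si](C(C)C)(C(C)C)C(C)C)c(Cc2ccccc2OCc2ccccc2)c1OCC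
F9 | step 11 | 8-{2-(benzyloxy)-5-[2-(benzyloxy)benzyl]benzyl}-6-[2-(benzyloxy)benzyl]-5-ethoxy-7-[(triisopropylsilyl)oxy]-4H-chromen-4-one | O=C1C=COc2c(Cc3cc(Cc4ccccc4OCc4ccccc4)ccc3OCc3ccccc3)c(O[Si](C(C)C)(C(C)C)C(C)C)c(Cc3ccccc3OCc3ccccc3)c(OCC)c21
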